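**Strategy**

- Retrosynthetic cuts, in order: the bond from C5 of the benzofuran to the acrylic chain (Heck); the C2–C3 bond of the dihydrofuran ring (carbene C–H insertion, with the C3 CH2OH carried as a methyl ester); the bond from arene carbon C3a to the carbene carbon (aryl Grignard plus dimethyl oxalate); the O1–C2 benzyl ether bond (Mitsunobu).
- Enabling feature: C2–C3 joins a CH (C2) flanked by ring oxygen O1 and the syringyl ring C to a carbon (C3) that sits on arene carbon C3a of ring A and bears a one-carbon oxygenated arm. This is the imprint of an aryl(ester)carbene inserting into an ether- and aryl-activated benzylic C–H bond.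
- Forward order: the two benzene rings (A and C) are bought and tied together through O1–C2; ring A then receives the glyoxylate and the diazo group; the five-membered ring B, the only ring made, closes at C2–C3; the acrylate is attached last at C5, followed by unmasking.
- Stereochemistry: C2 (S) comes from the chiral dirhodium carboxylate in the insertion; C3 comes from base equilibration of the kinetic cis ester to the trans ester under control of C2 (3R after reduction); the E alkene comes from the Heck reaction.

Key step: step 8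

Assumption: the sense of induction known for N-phthaloyl-tert-leucinate dirhodium catalysts with ortho-benzyloxy aryl diazoacetates is taken to carry over, so the (R)-ligand catalyst dirhodium tetrakis[N-phthaloyl-(R)-tert-leucinate], Rh2(R-PTTL)4, is expected to give the (2S,3R)-cis ester; if a test run shows the mirror-image sense, the (S)-ligand catalyst is used and nothing else changes.

Ring atoms are numbered as in 2,3-dihydro-1-benzofuran (O1, C2, C3, C3a, C4–C7, C7a).

**Route**

Step 1
Reactants: 1 4-bromo-2-methoxyphenol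
Product: 2 4-bromo-2-iodo-6-methoxyphenol
Conditions: NIS, TsOH·H2O (10 mol%), MeCN, 0 °C to rt
Reagents that add atoms: N-iodosuccinimide, O=C1CCC(=O)N1I
Why: Electrophilic aromatic iodination, in which the free phenol is the strongest director and its para position is blocked by bromine, so iodine should enter the one open ortho position.

Step 2
Reactants: 3 syringaldehyde (4-hydroxy-3,5-dimethoxybenzaldehyde)
Product: 4 3,5-dimethoxy-4-(triisopropylsilyloxy)benzaldehyde
Conditions: TIPSCl, imidazole, DMF, rt
Reagents that add atoms: triisopropylsilyl chloride, CC(C)[Si](Cl)(C(C)C)C(C)C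
Why: Imidazole-promoted O-silylation of a phenol; the bulky silyl ether between two methoxy groups is chosen to withstand Grignard, amidine base, hydride and Heck conditions and to leave with fluoride.

Step 3
Reactants: 4 3,5-dimethoxy-4-(triisopropylsilyloxy)benzaldehyde
Product: 5 [3,5-dimethoxy-4-(triisopropylsilyloxy)phenyl]methanol
Conditions: NaBH4, THF/MeOH, 0 °C
Reagents that add atoms: none
Why: Chemoselective borohydride reduction of an aryl aldehyde to the benzylic alcohol, brief and cold so that the aryl silyl ether is not touched.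

Step 4
Reactants: 2 4-bromo-2-iodo-6-methoxyphenol; 5 [3,5-dimethoxy-4-(triisopropylsilyloxy)phenyl]methanol
Product: 6 {4-[(4-bromo-2-iodo-6-methoxyphenoxy)methyl]-2,6-dimethoxyphenoxy}triisopropylsilane (aryl benzyl ether)
Conditions: PPh3, DIAD, THF, 0 °C to rt
Reagents that add atoms: none
Why: Mitsunobu etherification, in which the acidic halogenated phenol protonates the betaine and its phenoxide displaces the activated primary benzylic oxyphosphonium ion, so that no labile para-silyloxybenzyl halide has to be made.

Step 5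
Reactants: 6 {4-[(4-bromo-2-iodo-6-methoxyphenoxy)methyl]-2,6-dimethoxyphenoxy}triisopropylsilane; 7 dimethyl oxalate
Product: 9 methyl 2-[5-bromo-2-{[3,5-dimethoxy-4-(triisopropylsilyloxy)phenyl]methoxy}-3-methoxyphenyl]-2-oxoacetate, via arylmagnesium chloride 8 (not isolated)
Conditions: iPrMgCl·LiCl (1.1 equiv), THF, −40 °C; then transferred into 7 (3 equiv), THF, −78 to 0 °C; aq NH4Cl
Reagents that add atoms: none
Why: Halogen–magnesium exchange is far faster at the aryl iodide (helped by the ortho alkoxy group) than at the aryl bromide at −40 °C, and inverse addition of the Grignard reagent to excess dimethyl oxalate at −78 °C should stop at the chelated tetrahedral adduct and so deliver the α-keto ester and not a tertiary alcohol.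

Step 6
Reactants: 9 methyl 2-[5-bromo-2-{[3,5-dimethoxy-4-(triisopropylsilyloxy)phenyl]methoxy}-3-methoxyphenyl]-2-oxoacetate
Product: 10 methyl 2-[5-bromo-2-{[3,5-dimethoxy-4-(triisopropylsilyloxy)phenyl]methoxy}-3-methoxyphenyl]-2-(tosylhydrazono)acetate (C=N geometry not controlled)
Conditions: TsNHNH2, MeOH, 60 °C
Reagents that add atoms: p-toluenesulfonyl hydrazide, Cc1ccc(cc1)S(=O)(=O)NN
Why: Hydrazone condensation at the ketone carbonyl of the α-keto ester, which is much more electrophilic than the ester carbonyl and has only one ortho substituent beside it.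

Step 7
Reactants: 10 methyl 2-[5-bromo-2-{[3,5-dimethoxy-4-(triisopropylsilyloxy)phenyl]methoxy}-3-methoxyphenyl]-2-(tosylhydrazono)acetate
Product: 11 methyl 2-[5-bromo-2-{[3,5-dimethoxy-4-(triisopropylsilyloxy)phenyl]methoxy}-3-methoxyphenyl]-2-diazoacetate
Conditions: DBU, CH2Cl2, 0 °C to rt
Reagents that add atoms: none
Why: Bamford–Stevens reaction, in which the deprotonated tosylhydrazone expels p-toluenesulfinate already at room temperature because the diazo compound formed is stabilised by both the ester and the aryl ring.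

Step 8
Reactants: 11 methyl 2-[5-bromo-2-{[3,5-dimethoxy-4-(triisopropylsilyloxy)phenyl]methoxy}-3-methoxyphenyl]-2-diazoacetate
Product: 12 methyl (2S,3R)-5-bromo-2-[3,5-dimethoxy-4-(triisopropylsilyloxy)phenyl]-7-methoxy-2,3-dihydro-1-benzofuran-3-carboxylate (cis)
Conditions: Rh2(R-PTTL)4 (1 mol%), toluene, −60 °C
Reagents that add atoms: none
Why: The divalent rhodium catalyst takes N2 out of the donor/acceptor diazo ester to give an electrophilic rhodium-bound carbene at the future C3, which inserts into a benzylic C–H bond of the OCH2Ar arm through a concerted but asynchronous, hydride-transfer-like three-centre transition state, forming the C2–C3 bond and releasing the catalyst. The closest known reaction type is the enantioselective intramolecular 1,5 C–H insertion of ortho-benzyloxy aryl diazoacetates under chiral dirhodium carboxylate catalysis, which gives cis-2-aryl-2,3-dihydrobenzofuran-3-carboxylates. Ring B closes by 1,5-insertion: the carbene carbon on C3a bonds to the ether carbon on O1, so that O1, C2, C3, C3a and C7a make up the new five-membered ring on the existing arene. C2 is controlled by the chiral N-phthaloyl-tert-leucinate ligand sphere, which picks one of the two enantiotopic benzylic hydrogens, and C3 is set relative to C2 in the same transition state, with cis as the kinetic outcome. The step needs site selectivity, cis diastereoselectivity and enantioselectivity: the site is fixed because the OCH2 group holds the only C–H bonds in 1,5 relation to the carbene and is activated by both the ether oxygen and the electron-rich silyloxy-dimethoxyphenyl ring, while low temperature in non-coordinating toluene should secure the two stereoselectivities. The aryl bromide, the silyl ether and the methyl ethers are not expected to react with the carbene.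

Step 9
Reactants: 12 methyl (2S,3R)-5-bromo-2-[3,5-dimethoxy-4-(triisopropylsilyloxy)phenyl]-7-methoxy-2,3-dihydro-1-benzofuran-3-carboxylate (cis)
Product: 13 methyl (2S,3S)-5-bromo-2-[3,5-dimethoxy-4-(triisopropylsilyloxy)phenyl]-7-methoxy-2,3-dihydro-1-benzofuran-3-carboxylate (trans)
Conditions: DBU (1 equiv), THF, 50 °C
Reagents that add atoms: none
Why: Enolate-mediated epimerisation at C3, whose hydrogen is both benzylic and α to the ester, runs under thermodynamic control of the fixed C2 centre toward the trans isomer, which avoids the eclipsed aryl/ester pair on the five-membered ring; the non-nucleophilic amidine in an aprotic solvent should leave the aryl silyl ether in place.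

Step 10
Reactants: 13 methyl (2S,3S)-5-bromo-2-[3,5-dimethoxy-4-(triisopropylsilyloxy)phenyl]-7-methoxy-2,3-dihydro-1-benzofuran-3-carboxylate (trans)
Product: 14 [(2S,3R)-5-bromo-2-[3,5-dimethoxy-4-(triisopropylsilyloxy)phenyl]-7-methoxy-2,3-dihydro-1-benzofuran-3-yl]methanol (trans)
Conditions: LiBH4, THF, 0 °C to rt
Reagents that add atoms: none
Why: Borohydride ester reduction with LiBH4, which reduces esters but not aryl bromides or silyl ethers and is not basic enough to disturb C3 (the descriptor changes from 3S to 3R only through the change in substituent priorities).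

Step 11
Reactants: 14 [(2S,3R)-5-bromo-2-[3,5-dimethoxy-4-(triisopropylsilyloxy)phenyl]-7-methoxy-2,3-dihydro-1-benzofuran-3-yl]methanol; 15 methyl acrylate
Product: 16 methyl (E)-3-[(2S,3R)-2-[3,5-dimethoxy-4-(triisopropylsilyloxy)phenyl]-3-(hydroxymethyl)-7-methoxy-2,3-dihydro-1-benzofuran-5-yl]prop-2-enoate
Conditions: Pd(OAc)2 (5 mol%), P(o-tol)3 (12 mol%), Et3N, DMF, 100 °C
Reagents that add atoms: none
Why: Mizoroki–Heck reaction, in which zerovalent palladium adds oxidatively to the aryl bromide, syn carbopalladation of the acrylate and syn β-hydride elimination give the E cinnamate, and the free primary alcohol and the silyl ether are tolerated.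

Step 12
Reactants: 16 methyl (E)-3-[(2S,3R)-2-[3,5-dimethoxy-4-(triisopropylsilyloxy)phenyl]-3-(hydroxymethyl)-7-methoxy-2,3-dihydro-1-benzofuran-5-yl]prop-2-enoate
Product: 17 methyl (E)-3-[(2S,3R)-2-(4-hydroxy-3,5-dimethoxyphenyl)-3-(hydroxymethyl)-7-methoxy-2,3-dihydro-1-benzofuran-5-yl]prop-2-enoate
Conditions: TBAF/AcOH (equimolar), THF, 0 °C
Reagents that add atoms: none
Why: Fluoride desilylation of the aryl silyl ether, buffered with acetic acid so that the liberated phenol stays protonated and the para-hydroxybenzylic C2–O1 bond is not opened through a quinone methide.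

Step 13
Reactants: 17 methyl (E)-3-[(2S,3R)-2-(4-hydroxy-3,5-dimethoxyphenyl)-3-(hydroxymethyl)-7-methoxy-2,3-dihydro-1-benzofuran-5-yl]prop-2-enoate
Product: 19 (E)-3-[(2S,3R)-2-(4-hydroxy-3,5-dimethoxyphenyl)-3-(hydroxymethyl)-7-methoxy-2,3-dihydro-1-benzofuran-5-yl]prop-2-enoic acid (CNP0224723.1), via dilithium salt 18 (not isolated)
Conditions: LiOH·H2O, THF/MeOH/H2O, rt; then 1 M HCl to pH 3, 0 °C
Reagents that add atoms: lithium hydroxide, [Li+].[OH-]
Why: Ester saponification by acyl–oxygen cleavage at room temperature, safe here because C3 no longer carries an acidifying group that could trigger β-elimination of O1, and followed by cold, mild acidification that should not ionise the electron-rich benzylic ether.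

**Compound list**

1 | 4-bromo-2-methoxyphenol | COc1cc(Br)ccc1O | starting material
2 | 4-bromo-2-iodo-6-methoxyphenol | COc1cc(Br)cc(I)c1O | intermediate
3 | syringaldehyde | COc1cc(C=O)cc(OC)c1O | starting material
4 | 3,5-dimethoxy-4-(triisopropylsilyloxy)benzaldehyde | COc1cc(C=O)cc(OC)c1O[Si](C(C)C)(C(C)C)C(C)C | intermediate
5 | [3,5-dimethoxy-4-(triisopropylsilyloxy)phenyl]methanol | COc1cc(CO)cc(OC)c1O[Si](C(C)C)(C(C)C)C(C)C | intermediate
6 | {4-[(4-bromo-2-iodo-6-methoxyphenoxy)methyl]-2,6-dimethoxyphenoxy}triisopropylsilane | COc1cc(Br)cc(I)c1OCc1cc(OC)c(O[Si](C(C)C)(C(C)C)C(C)C)c(OC)c1 | intermediate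
7 | dimethyl oxalate | COC(=O)C(=O)OC | starting material
8 | [5-bromo-2-{[3,5-dimethoxy-4-(triisopropylsilyloxy)phenyl]methoxy}-3-methoxyphenyl]magnesium chloride, LiCl complex (not isolated) | COc1cc(Br)cc([Mg]Cl)c1OCc1cc(OC)c(O[Si](C(C)C)(C(C)C)C(C)C)c(OC)c1 | intermediate
9 | methyl 2-[5-bromo-2-{[3,5-dimethoxy-4-(triisopropylsilyloxy)phenyl]methoxy}-3-methoxyphenyl]-2-oxoacetate | COC(=O)C(=O)c1cc(Br)cc(OC)c1OCc1cc(OC)c(O[Si](C(C)C)(C(C)C)C(C)C)c(OC)c1 | intermediate
10 | methyl 2-[5-bromo-2-{[3,5-dimethoxy-4-(triisopropylsilyloxy)phenyl]methoxy}-3-methoxyphenyl]-2-(tosylhydrazono)acetate | COC(=O)C(=NNS(=O)(=O)c1ccc(C)cc1)c1cc(Br)cc(OC)c1OCc1cc(OC)c(O[Si](C(C)C)(C(C)C)C(C)C)c(OC)c1 | intermediate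
11 | methyl 2-[5-bromo-2-{[3,5-dimethoxy-4-(triisopropylsilyloxy)phenyl]methoxy}-3-methoxyphenyl]-2-diazoacetate | COC(=O)C(=[N+]=[N-])c1cc(Br)cc(OC)c1OCc1cc(OC)c(O[Si](C(C)C)(C(C)C)C(C)C)c(OC)c1 | intermediate
12 | methyl (2S,3R)-5-bromo-2-[3,5-dimethoxy-4-(triisopropylsilyloxy)phenyl]-7-methoxy-2,3-dihydro-1-benzofuran-3-carboxylate (cis) | COc1cc([C@H]2Oc3c(OC)cc(Br)cc3[C@H]2C(=O)OC)cc(OC)c1O[Si](C(C)C)(C(C)C)C(C)C | intermediate
13 | methyl (2S,3S)-5-bromo-2-[3,5-dimethoxy-4-(triisopropylsilyloxy)phenyl]-7-methoxy-2,3-dihydro-1-benzofuran-3-carboxylate (trans) | COc1cc([C@H]2Oc3c(OC)cc(Br)cc3[C@@H]2C(=O)OC)cc(OC)c1O[Si](C(C)C)(C(C)C)C(C)C | intermediate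
14 | [(2S,3R)-5-bromo-2-[3,5-dimethoxy-4-(triisopropylsilyloxy)phenyl]-7-methoxy-2,3-dihydro-1-benzofuran-3-yl]methanol (trans) | COc1cc([C@H]2Oc3c(OC)cc(Br)cc3[C@@H]2CO)cc(OC)c1O[Si](C(C)C)(C(C)C)C(C)C | intermediate
15 | methyl acrylate | C=CC(=O)OC | starting material
16 | methyl (E)-3-[(2S,3R)-2-[3,5-dimethoxy-4-(triisopropylsilyloxy)phenyl]-3-(hydroxymethyl)-7-methoxy-2,3-dihydro-1-benzofuran-5-yl]prop-2-enoate | COc1cc([C@H]2Oc3c(OC)cc(/C=C/C(=O)OC)cc3[C@@H]2CO)cc(OC)c1O[Si](C(C)C)(C(C)C)C(C)C | intermediate
17 | methyl (E)-3-[(2S,3R)-2-(4-hydroxy-3,5-dimethoxyphenyl)-3-(hydroxymethyl)-7-methoxy-2,3-dihydro-1-benzofuran-5-yl]prop-2-enoate | COc1cc([C@H]2Oc3c(OC)cc(/C=C/C(=O)OC)cc3[C@@H]2CO)cc(OC)c1O | intermediate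
18 | dilithium phenoxide carboxylate of the target (not isolated) | [Li+].[Li+].COc1cc([C@H]2Oc3c(OC)cc(/C=C/C(=O)[O-])cc3[C@@H]2CO)cc(OC)c1[O-] | intermediate
19 | (E)-3-[(2S,3R)-2-(4-hydroxy-3,5-dimethoxyphenyl)-3-(hydroxymethyl)-7-methoxy-2,3-dihydro-1-benzofuran-5-yl]prop-2-enoic acid (CNP0224723.1) | COc1cc([C@H]2Oc3c(OC)cc(/C=C/C(=O)O)cc3[C@@H]2CO)cc(OC)c1O | target

**Step count**

Total: 13 steps. Longest linear sequence: 12 steps (steps 2 to 13, from syringaldehyde 3); the branch from 1 joins at step 4.

**Steps most likely to fail**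

Step 8. The methoxy group next to the benzyloxy arm may twist that arm out of the arene plane, so that the catalyst differentiates the two enantiotopic hydrogens or the cis/trans transition states poorly; slowed insertion at low temperature could also let carbene dimerisation compete. The fallback gives up catalyst control in favour of resolution. Setting out from diazo ester 11, Rh2(OAc)4 in CH2Cl2 at rt should give the racemic cis/trans ester mixture F1. Equilibration with DBU should converge it on the racemic trans ester F2, and LiBH4 should reduce this to the racemic trans alcohol F3. Preparative chromatography on a chiral stationary phase would then separate the wanted (2S,3R)-enantiomer, which is compound 14, from the unwanted (2R,3S)-alcohol F4. The route is rejoined at 14.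

Step 9. The ester enolate may expel the ring oxygen (retro-oxa-Michael opening of ring B) and re-close without facial control, eroding the C2 configuration; alternatively the equilibration may stall or the silyl ether may be lost on prolonged heating with base. The fallback moves the epimerisation to the aldehyde oxidation level, where a weak base at room temperature suffices. Setting out from cis ester 12, LiBH4 should give the cis (2S,3S)-alcohol F5, and Dess–Martin periodinane the cis (2S,3R)-aldehyde F6. Catalytic Et3N in CH2Cl2 at rt should equilibrate this to the trans (2S,3S)-aldehyde F7, and NaBH4 would reduce it to alcohol 14, where the route is rejoined.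

Step 11. Oxidative addition into the electron-rich aryl bromide may be slow, with decay of the catalyst to palladium metal and competing protodebromination or silyl loss at the temperature required. The fallback replaces the palladium coupling by carbonyl olefination. Setting out from bromide 14, n-BuLi (1 equiv) and then t-BuLi (2 equiv) in THF at −78 °C should generate the lithium alkoxide aryllithium F8 (not isolated), which DMF would convert to the C5 aldehyde F9. A Wittig reaction with Ph3P=CHCO2Me in toluene at 60 °C should then give the E ester 16, where the route is rejoined.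

**Further compounds**

F1 | step 8 | racemic methyl 5-bromo-2-[3,5-dimethoxy-4-(triisopropylsilyloxy)phenyl]-7-methoxy-2,3-dihydro-1-benzofuran-3-carboxylate, cis/trans mixture | COc1cc(C2Oc3c(OC)cc(Br)cc3C2C(=O)OC)cc(OC)c1O[Si](C(C)C)(C(C)C)C(C)C
F2 | step 8 | racemic trans ester, (2S,3S) and (2R,3R) in equal parts | COc1cc([C@H]2Oc3c(OC)cc(Br)cc3[C@@H]2C(=O)OC)cc(OC)c1O[Si](C(C)C)(C(C)C)C(C)C.COc1cc([C@@H]2Oc3c(OC)cc(Br)cc3[C@H]2C(=O)OC)cc(OC)c1O[Si](C(C)C)(C(C)C)C(C)C
F3 | step 8 | racemic trans alcohol, (2S,3R) and (2R,3S) in equal parts | COc1cc([C@H]2Oc3c(OC)cc(Br)cc3[C@@H]2CO)cc(OC)c1O[Si](C(C)C)(C(C)C)C(C)C.COc1cc([C@@H]2Oc3c(OC)cc(Br)cc3[C@H]2CO)cc(OC)c1O[Si](C(C)C)(C(C)C)C(C)C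
F4 | step 8 | [(2R,3S)-5-bromo-2-[3,5-dimethoxy-4-(triisopropylsilyloxy)phenyl]-7-methoxy-2,3-dihydro-1-benzofuran-3-yl]methanol, unwanted enantiomer | COc1cc([C@@H]2Oc3c(OC)cc(Br)cc3[C@H]2CO)cc(OC)c1O[Si](C(C)C)(C(C)C)C(C)C
F5 | step 9 | [(2S,3S)-5-bromo-2-[3,5-dimethoxy-4-(triisopropylsilyloxy)phenyl]-7-methoxy-2,3-dihydro-1-benzofuran-3-yl]methanol (cis) | COc1cc([C@H]2Oc3c(OC)cc(Br)cc3[C@H]2CO)cc(OC)c1O[Si](C(C)C)(C(C)C)C(C)C
F6 | step 9 | (2S,3R)-5-bromo-2-[3,5-dimethoxy-4-(triisopropylsilyloxy)phenyl]-7-methoxy-2,3-dihydro-1-benzofuran-3-carbaldehyde (cis) | COc1cc([C@H]2Oc3c(OC)cc(Br)cc3[C@H]2C=O)cc(OC)c1O[Si](C(C)C)(C(C)C)C(C)C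
F7 | step 9 | (2S,3S)-5-bromo-2-[3,5-dimethoxy-4-(triisopropylsilyloxy)phenyl]-7-methoxy-2,3-dihydro-1-benzofuran-3-carbaldehyde (trans) | COc1cc([C@H]2Oc3c(OC)cc(Br)cc3[C@@H]2C=O)cc(OC)c1O[Si](C(C)C)(C(C)C)C(C)C
F8 | step 11 | lithium alkoxide aryllithium derived from 14 (not isolated) | COc1cc([C@H]2Oc3c(OC)cc([Li])cc3[C@@H]2CO[Li])cc(OC)c1O[Si](C(C)C)(C(C)C)C(C)C
F9 | step 11 | (2S,3R)-2-[3,5-dimethoxy-4-(triisopropylsilyloxy)phenyl]-3-(hydroxymethyl)-7-methoxy-2,3-dihydro-1-benzofuran-5-carbaldehyde | COc1cc([C@H]2Oc3c(OC)cc(C=O)cc3[C@@H]2CO)cc(OC)c1O[Si](C(C)C)(C(C)C)C(C)C
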